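The earlier runs and the new flask stem from a simulated flask with constants of no real substance; scatter was added.

A slow loss of intermediate A showed in the birch run, so I asked how slow it was against the fall of starting material. Oak is the flask asked about, and birch ran on for days.

| flask | starting material | partner | remark | time |
|---|---|---|---|---|
| oak | 0.10 M | 0.25 M (fed, over 80 min) | the very flask that is asked about, followed so far; the fed solution adds 0.25 times the starting volume |  |
| birch | 0.20 M | 0.25 M (fed, over 80 min) | run made earlier; the fed solution adds 0.25 times the starting volume |  |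
| flask | 0.10 M | 0.250 M (fed, over 80 min) | the fed solution adds 0.25 times the starting volume | 10 d |

oak run (percent of the starting material charged)

| time / h | intermediate A / % | product / % | starting material / % |
|---|---|---|---|
| 2.50 | 12.5 | 1.2 | 71.3 |
| 6.00 | 23.3 | 0.3 | 46.0 |
| 12.0 | 30.5 | 0 | 19.9 |
| 20.0 | 32.1 | 0.7 | 5.6 |
| 25.0 | 32.3 | 2.0 | 4.1 |
| 30.0 | 32.3 | 3.4 | 1.2 |
| 40.0 | 31.3 | 4.7 | 0.7 |

birch run (percent of the starting material charged)

| time / d | intermediate A / % | product / % | starting material / % |
|---|---|---|---|
| 1.04 | 32.8 | 1.8 | 2.9 |
| 2.08 | 27.8 | 5.9 | 0 |
| 3.00 | 27.5 | 10.4 | 0 |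
| 4.00 | 21.6 | 17.4 | 0 |
| 5.00 | 21.7 | 21.4 | 0.2 |
| 6.00 | 19.6 | 23.8 | 0 |
| 8.00 | 16.9 | 31.5 | 0.3 |

(each reading ± 1 percentage point)

1. the best time, 10 d at the latest, for intermediate A
2. the amount of intermediate A, in percent of the starting material charged, at that time

- amounts are per litre of the starting volume; all of the dose is in the solution fed
- the earlier runs were read with a standard deviation of 1 percentage point

A first-order constant k is the fraction of a species lost per unit time. In oak, starting material fell from 71.3% at 2.50 h to 19.9% at 12.0 h. I therefore read its constant as k_S = 0.134 h⁻¹. In birch, intermediate A fell from 27.8% at 2.08 d to 16.9% at 8.00 d, so I read an apparent loss constant k_L = 0.0841 d⁻¹. Starting material fell much faster than intermediate A did. I assumed that k_L held for oak too, although birch was charged with twice the starting material.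

A species that starts from none, is supplied by one first-order decay and is lost by another stops rising when gain equals loss. That happens at ln(k_S/k_L)/(k_S − k_L), which gave me 1.16 d. I call this t*, the peak time. It fell between oak's readings at 25.0 h and 30.0 h. Both read 32.3%, so I expected about that height.

The forecast gave 1.1 d and 32.5%: “The flat top and the data suggest about 1.1 d, with A near 32.5%”. My t* was slightly later.

The simulation gave 1.15 d and 31.8%.

    partner + intermediate B → product (k = 0.110 L mol⁻¹ h⁻¹)
    starting material → intermediate A (k = 0.0770 h⁻¹)
    partner + intermediate A → intermediate B (k = 0.120 L mol⁻¹ h⁻¹)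
    intermediate A ⇌ intermediate E (K = 1.10, k = 0.0900 h⁻¹)
    intermediate B ⇌ intermediate D (K = 0.560, k = 0.0920 h⁻¹)
    intermediate C ⇌ intermediate E (K = 38.0, k = 0.0970 h⁻¹)
    starting material → intermediate C (k = 0.0550 h⁻¹)

The forward step from intermediate A to intermediate E alone, its way back not counted, had a half-life of 0.32 d. That was shorter than the 0.96 d of partner + intermediate A to intermediate B, reckoned as if the whole charge were there at once, and both were shorter than t*. A neighbour with a quarter of this flask's partner reached 41.0% and still held 31.5% at the end.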